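**Retrosynthetic overview**
- Plakortolide L (25) is opened at the γ-lactone (closed last, C4–O onto a C3 acetate arm); the C2–C3 bond comes from a ketene silyl acetal and the C3 peroxycarbenium ion of 3-methoxy-1,2-dioxan-4-ol 22.
- The 1,2-dioxane (O1–O2–C3–C4–C5–C6) is closed first, through the O1–C6 bond, by a Pd(II) syn-SN2′ attack of the C3 hydroperoxy acetal of 20 on the C6=C1′ alkene with loss of the C2′ hydroxyl.
- The strategy rests on C6, the quaternary peroxide carbon (CH3 and C12 chain): its chain neighbours C1′ and C2′ serve as alkene carbon and (S)-carbinol, so the configuration of C2′ is relayed to C6.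
- 20 comes from enone 16 (CBS reduction sets C2′), made from (E)-iodoalkene 11 and Weinreb amide 14; 11 comes from alkyne diol 6 (Zr-catalysed methylalumination/iodination), and 6 from (R)-2-methylglycidol 1 (source of C4) and TMS-acetylene 3.
- Ring order: 1,2-dioxane (step 13), then γ-lactone (step 16).

Key step: step 13

Remark: plakortolide numbering is used (C1 lactone carbonyl, C3 peroxy CH, C4 and C6 quaternary, C1′–C12′ chain). C3 is carried as an epimer mixture from step 11 to step 15, where it becomes planar, so it is left undefined in those SMILES.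

**Step 1**
Reactants: 1 (R)-2-methylglycidol
Product: 2 (S)-tert-butyldimethyl[(2-methyloxiran-2-yl)methoxy]silane
Conditions: TBSCl, imidazole, CH2Cl2, 0 °C → rt
Reagents that add atoms: tert-butyldimethylsilyl chloride CC(C)(C)[Si](C)(C)Cl
Why: Imidazole-mediated silylation of the primary alcohol leaves the epoxide and the quaternary stereocentre untouched (the descriptor changes only through CIP priorities).

**Step 2**
Reactants: 2 (S)-tert-butyldimethyl[(2-methyloxiran-2-yl)methoxy]silane, 3 ethynyltrimethylsilane
Product: 5 (S)-1-[(tert-butyldimethylsilyl)oxy]-2-methyl-5-(trimethylsilyl)pent-4-yn-2-ol, via lithium (trimethylsilyl)acetylide 4 (not isolated)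
Conditions: 3, n-BuLi, THF, −78 °C; BF3·OEt2; then 2, −78 °C; aq. NH4Cl
Reagents that add atoms: none
Why: Yamaguchi–Hirao alkynylation: the BF3-activated epoxide is opened by the acetylide at its unsubstituted CH2 terminus (SN2), so the tertiary carbinol carbon (future C4) is not touched and keeps its configuration.

**Step 3**
Reactants: 5 (S)-1-[(tert-butyldimethylsilyl)oxy]-2-methyl-5-(trimethylsilyl)pent-4-yn-2-ol
Product: 6 (S)-2-methylpent-4-yne-1,2-diol
Conditions: TBAF, THF, 0 °C → rt
Reagents that add atoms: none
Why: Fluoride cleaves the O–Si and the C(sp)–Si bond in one operation, giving the terminal alkyne needed for carbometalation.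

**Step 4**
Reactants: 6 (S)-2-methylpent-4-yne-1,2-diol, 7 trimethylaluminium
Product: 9 (2S,4E)-5-iodo-2,4-dimethylpent-4-ene-1,2-diol, via aluminated (E)-alkenylalane 8 (not isolated)
Conditions: Me3Al (4 equiv), Cp2ZrCl2 (0.25 equiv), CH2Cl2, 0 °C → rt; then I2, THF, −30 → 0 °C; aq. Rochelle salt, Na2S2O3
Reagents that add atoms: iodine II
Why: Negishi zirconium-catalysed methylalumination adds CH3 and Al syn across the terminal alkyne with methyl on the internal carbon (the hydroxyls ride as aluminium alkoxides), and iodinolysis of the C–Al bond with retention fixes the (E)-trisubstituted iodoalkene.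

**Step 5**
Reactants: 9 (2S,4E)-5-iodo-2,4-dimethylpent-4-ene-1,2-diol
Product: 10 (2S,4E)-2-hydroxy-5-iodo-2,4-dimethylpent-4-enal
Conditions: (COCl)2, DMSO, CH2Cl2, −78 °C; Et3N, −78 → 0 °C
Reagents that add atoms: none
Why: Swern oxidation converts only the primary alcohol; the tertiary carbinol cannot be oxidised and activated DMSO does not cleave the glycol.

**Step 6**
Reactants: 10 (2S,4E)-2-hydroxy-5-iodo-2,4-dimethylpent-4-enal
Product: 11 (2S,4E)-5-iodo-1,1-dimethoxy-2,4-dimethylpent-4-en-2-ol
Conditions: HC(OMe)3, MeOH, p-TsOH·H2O (cat.), rt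
Reagents that add atoms: trimethyl orthoformate COC(OC)OC; methanol CO
Why: Acid-catalysed acetalisation with orthoformate as water scavenger; it is placed here, on the acid-stable iodoalkene, so that this strong-acid step stays away from the later acid-labile allylic alcohol.

**Step 7**
Reactants: 12 11-phenylundecanoic acid
Product: 14 N-methoxy-N-methyl-11-phenylundecanamide, via acyl imidazolide 13 (not isolated)
Conditions: CDI, CH2Cl2, rt; then MeNH(OMe)·HCl, rt
Reagents that add atoms: N,O-dimethylhydroxylamine hydrochloride CNOC.Cl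
Why: Weinreb amide formation through the acyl imidazolide, a standard activation of an unhindered carboxylic acid.

**Step 8**
Reactants: 11 (2S,4E)-5-iodo-1,1-dimethoxy-2,4-dimethylpent-4-en-2-ol, 14 N-methoxy-N-methyl-11-phenylundecanamide
Product: 16 (2S,4E)-2-hydroxy-1,1-dimethoxy-2,4-dimethyl-16-phenylhexadec-4-en-6-one, via alkenyllithium lithium alkoxide 15 (not isolated)
Conditions: t-BuLi (3.1 equiv), Et2O, −78 °C; then 14, THF, −78 → −20 °C; aq. NH4Cl
Reagents that add atoms: none
Why: Iodine–lithium exchange (after deprotonation of the tertiary OH) proceeds with retention of alkene geometry, and acylation by the Weinreb amide stops at the ketone because of the chelated tetrahedral intermediate.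

**Step 9**
Reactants: 16 (2S,4E)-2-hydroxy-1,1-dimethoxy-2,4-dimethyl-16-phenylhexadec-4-en-6-one
Product: 17 (2S,4E,6S)-1,1-dimethoxy-2,4-dimethyl-16-phenylhexadec-4-ene-2,6-diol
Conditions: (R)-2-methyl-CBS-oxazaborolidine (0.5 equiv), catecholborane (2.5 equiv), toluene, −78 °C; MeOH, aq. NaOH
Reagents that add atoms: none
Why: Corey–Bakshi–Shibata reduction: with the (R)-oxazaborolidine the alkenyl group acts as the large substituent and hydride is delivered 1,2 under reagent control to give the (S)-carbinol (C2′), as in the reduction of alkenyl n-alkyl ketones.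

**Step 10**
Reactants: 17 (2S,4E,6S)-1,1-dimethoxy-2,4-dimethyl-16-phenylhexadec-4-ene-2,6-diol
Product: 18 (2S,4E,6S)-6-[(tert-butyldiphenylsilyl)oxy]-1,1-dimethoxy-2,4-dimethyl-16-phenylhexadec-4-en-2-ol
Conditions: TBDPSCl, imidazole, DMF, rt
Reagents that add atoms: tert-butyldiphenylsilyl chloride CC(C)(C)[Si](Cl)(c1ccccc1)c1ccccc1
Why: Only the secondary allylic alcohol is silylated (the tertiary one is too hindered), and the acid-robust silyl ether is there to keep the allylic C–O bond from ionising in step 11.

**Step 11**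
Reactants: 18 (2S,4E,6S)-6-[(tert-butyldiphenylsilyl)oxy]-1,1-dimethoxy-2,4-dimethyl-16-phenylhexadec-4-en-2-ol
Product: 19 (1RS,2S,4E,6S)-6-[(tert-butyldiphenylsilyl)oxy]-1-hydroperoxy-1-methoxy-2,4-dimethyl-16-phenylhexadec-4-en-2-ol
Conditions: urea·H2O2 (10 equiv), Sc(OTf)3 (10 mol%), MeOH, 0 °C → rt
Reagents that add atoms: hydrogen peroxide (as urea adduct) OO
Why: Lewis-acid-catalysed perhydrolysis of a dimethyl acetal (exchange through the oxocarbenium ion, H2O2 being the better nucleophile) stops at the monohydroperoxy acetal in methanol; the new C3 centre forms as an epimer mixture, which is of no consequence.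

**Step 12**
Reactants: 19 (1RS,2S,4E,6S)-6-[(tert-butyldiphenylsilyl)oxy]-1-hydroperoxy-1-methoxy-2,4-dimethyl-16-phenylhexadec-4-en-2-ol
Product: 20 (1RS,2S,4E,6S)-1-hydroperoxy-1-methoxy-2,4-dimethyl-16-phenylhexadec-4-ene-2,6-diol
Conditions: TBAF, AcOH (1:1), THF, 0 °C → rt
Reagents that add atoms: none
Why: Acetic-acid-buffered fluoride cleaves the Si–O bond under near-neutral conditions, which should spare both the hydroperoxy acetal (base- and reductant-sensitive) and the freed allylic alcohol (acid-sensitive).

**Step 13**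
Reactants: 20 (1RS,2S,4E,6S)-1-hydroperoxy-1-methoxy-2,4-dimethyl-16-phenylhexadec-4-ene-2,6-diol
Product: 21 (3RS,4S,6R)-3-methoxy-4,6-dimethyl-6-[(1E)-12-phenyldodec-1-en-1-yl]-1,2-dioxan-4-ol
Conditions: PdCl2(MeCN)2 (10 mol%), THF, 0 °C
Reagents that add atoms: none
Why: Proposed new method: PdCl2(MeCN)2 is expected to bind the C6=C1′ alkene on the face of the C2′ hydroxyl, the terminal oxygen of the C3 hydroperoxide then adds to C6 in a syn oxypalladation, and syn elimination of Pd(OH)Cl from C1′/C2′ releases water, the (E) chain alkene and Pd(II), so that overall the OOH displaces the allylic OH in a syn SN2′ sense. The closest known reactions are the Pd(II)-catalysed cyclisations of hydroxy allylic alcohols to 2-alkenyl tetrahydropyrans with 1,3-chirality transfer and the Pd(II)-mediated cyclisations of unsaturated hydroperoxides to 1,2-dioxanes; a hydroperoxy acetal as the nucleophile in the SN2′ manifold is the untested combination. The 1,2-dioxane closes in the 6-exo-trig mode (O–O–C3–C4–C5–C6). The new C6 stereocentre is controlled by the (S)-C2′ carbinol together with the (E) geometry: allylic 1,3-strain with the C6 methyl holds the C2′–H in the alkene plane, the OH then lies on one face, and O–C6 bond formation is confined to that face, giving the (6R)-alkenyl dioxane (6S once the chain is saturated), independent of ring conformation. The step needs faithful chirality transfer and chemoselection for the hydroperoxide over the two hydroxyls; the first is served by a neutral Pd(II) catalyst at 0 °C that avoids ionisation to the allyl cation, the second by ring size, since the C4 hydroxyl could only close an oxetane.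

**Step 14**
Reactants: 21 (3RS,4S,6R)-3-methoxy-4,6-dimethyl-6-[(1E)-12-phenyldodec-1-en-1-yl]-1,2-dioxan-4-ol
Product: 22 (3RS,4S,6S)-3-methoxy-4,6-dimethyl-6-(12-phenyldodecyl)-1,2-dioxan-4-ol
Conditions: KO2CN=NCO2K (10 equiv), AcOH, MeOH/CH2Cl2, 0 °C → rt
Reagents that add atoms: none
Why: Diimide reduction transfers H2 concertedly to the disubstituted alkene and leaves the O–O bond intact; it also removes the ionisable tertiary allylic peroxide before the Lewis acid step.

**Step 15**
Reactants: 22 (3RS,4S,6S)-3-methoxy-4,6-dimethyl-6-(12-phenyldodecyl)-1,2-dioxan-4-ol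
Product: 24 methyl 2-[(3S,4S,6S)-4,6-dimethyl-6-(12-phenyldodecyl)-4-[(trimethylsilyl)oxy]-1,2-dioxan-3-yl]acetate, via O-trimethylsilyl ether 23 (not isolated)
Conditions: CH2=C(OMe)OSiMe3 (4 equiv), CH2Cl2, rt, 1 h; then TMSOTf (0.3 equiv), −78 °C; Et3N, aq. NaHCO3
Reagents that add atoms: 1-methoxy-1-(trimethylsilyloxy)ethene C=C(OC)O[Si](C)(C)C
Why: Mukaiyama-type substitution of a 3-alkoxy-1,2-dioxane: after in situ O-silylation, TMSOTf ionises the C3 methoxy group to the peroxycarbenium ion, which the ketene silyl acetal should attack axially on the half-chair that keeps the C4–CH3 bond pseudoaxial and the C4–O bond pseudoequatorial (the preference known for 2-alkoxy oxocarbenium ions), so that the new C2–C3 bond is cis to the C4 oxygen and both C3 epimers of 22 converge.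

**Step 16**
Reactants: 24 methyl 2-[(3S,4S,6S)-4,6-dimethyl-6-(12-phenyldodecyl)-4-[(trimethylsilyl)oxy]-1,2-dioxan-3-yl]acetate
Product: 25 plakortolide L, the cis-fused 1,2-dioxane γ-lactone with 3S,4S,6S configuration
Conditions: p-TsOH·H2O (10 mol%), wet CH2Cl2, rt
Reagents that add atoms: none
Why: Acid removes the tertiary TMS ether and the γ-hydroxy ester closes to the γ-lactone (5-exo-trig transesterification), which only the cis adduct can do, so the C3/C4 relationship of the target is secured and any trans adduct is left behind.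

**Compound list**
1 | (R)-2-methylglycidol | C1[C@](CO)(C)O1 | starting material
2 | (S)-tert-butyldimethyl[(2-methyloxiran-2-yl)methoxy]silane | C1[C@](CO[Si](C)(C)C(C)(C)C)(C)O1 | intermediate
3 | ethynyltrimethylsilane | C#C[Si](C)(C)C | starting material
4 | lithium (trimethylsilyl)acetylide | [Li+].[C-]#C[Si](C)(C)C | intermediate
5 | (S)-1-[(tert-butyldimethylsilyl)oxy]-2-methyl-5-(trimethylsilyl)pent-4-yn-2-ol | CC(C)(C)[Si](C)(C)OC[C@@](C)(O)CC#C[Si](C)(C)C | intermediate
6 | (S)-2-methylpent-4-yne-1,2-diol | OC[C@@](C)(O)CC#C | intermediate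
7 | trimethylaluminium | C[Al](C)C | starting material
8 | (E)-alkenyldimethylalane of 6 with both hydroxyls as dimethylaluminium alkoxides | C[Al](C)OC[C@@](C)(O[Al](C)C)C/C(C)=C/[Al](C)C | intermediate
9 | (2S,4E)-5-iodo-2,4-dimethylpent-4-ene-1,2-diol | OC[C@@](C)(O)C/C(C)=C/I | intermediate
10 | (2S,4E)-2-hydroxy-5-iodo-2,4-dimethylpent-4-enal | O=C[C@@](C)(O)C/C(C)=C/I | intermediate
11 | (2S,4E)-5-iodo-1,1-dimethoxy-2,4-dimethylpent-4-en-2-ol | COC(OC)[C@@](C)(O)C/C(C)=C/I | intermediate
12 | 11-phenylundecanoic acid | OC(=O)CCCCCCCCCCc1ccccc1 | starting material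
13 | 1-(1H-imidazol-1-yl)-11-phenylundecan-1-one | O=C(CCCCCCCCCCc1ccccc1)n1ccnc1 | intermediate
14 | N-methoxy-N-methyl-11-phenylundecanamide | CON(C)C(=O)CCCCCCCCCCc1ccccc1 | intermediate
15 | (E)-alkenyllithium of 11 with the tertiary hydroxyl as lithium alkoxide | COC(OC)[C@@](C)(O[Li])C/C(C)=C/[Li] | intermediate
16 | (2S,4E)-2-hydroxy-1,1-dimethoxy-2,4-dimethyl-16-phenylhexadec-4-en-6-one | COC(OC)[C@@](C)(O)C/C(C)=C/C(=O)CCCCCCCCCCc1ccccc1 | intermediate
17 | (2S,4E,6S)-1,1-dimethoxy-2,4-dimethyl-16-phenylhexadec-4-ene-2,6-diol | COC(OC)[C@@](C)(O)C/C(C)=C/[C@@H](O)CCCCCCCCCCc1ccccc1 | intermediate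
18 | (2S,4E,6S)-6-[(tert-butyldiphenylsilyl)oxy]-1,1-dimethoxy-2,4-dimethyl-16-phenylhexadec-4-en-2-ol | COC(OC)[C@@](C)(O)C/C(C)=C/[C@@H](O[Si](c1ccccc1)(c1ccccc1)C(C)(C)C)CCCCCCCCCCc1ccccc1 | intermediate
19 | (1RS,2S,4E,6S)-6-[(tert-butyldiphenylsilyl)oxy]-1-hydroperoxy-1-methoxy-2,4-dimethyl-16-phenylhexadec-4-en-2-ol | COC(OO)[C@@](C)(O)C/C(C)=C/[C@@H](O[Si](c1ccccc1)(c1ccccc1)C(C)(C)C)CCCCCCCCCCc1ccccc1 | intermediate
20 | (1RS,2S,4E,6S)-1-hydroperoxy-1-methoxy-2,4-dimethyl-16-phenylhexadec-4-ene-2,6-diol (key-step precursor) | COC(OO)[C@@](C)(O)C/C(C)=C/[C@@H](O)CCCCCCCCCCc1ccccc1 | intermediate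
21 | (3RS,4S,6R)-3-methoxy-4,6-dimethyl-6-[(1E)-12-phenyldodec-1-en-1-yl]-1,2-dioxan-4-ol (key-step product) | C[C@]1(/C=C/CCCCCCCCCCc2ccccc2)C[C@](C)(O)C(OC)OO1 | intermediate
22 | (3RS,4S,6S)-3-methoxy-4,6-dimethyl-6-(12-phenyldodecyl)-1,2-dioxan-4-ol | C[C@]1(CCCCCCCCCCCCc2ccccc2)C[C@](C)(O)C(OC)OO1 | intermediate
23 | trimethylsilyl ether of 22 at the C4 hydroxyl | C[C@]1(CCCCCCCCCCCCc2ccccc2)C[C@](C)(O[Si](C)(C)C)C(OC)OO1 | intermediate
24 | methyl 2-[(3S,4S,6S)-4,6-dimethyl-6-(12-phenyldodecyl)-4-[(trimethylsilyl)oxy]-1,2-dioxan-3-yl]acetate | C[C@]1(CCCCCCCCCCCCc2ccccc2)C[C@](C)(O[Si](C)(C)C)[C@H](CC(=O)OC)OO1 | intermediate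
25 | plakortolide L (3S,4S,6S) | C[C@]1(CCCCCCCCCCCCc2ccccc2)C[C@]2(C)OC(=O)C[C@@H]2OO1 | target

**Step count and risks**

Total: 16 steps. Longest linear sequence: 15 steps (from 1 through steps 1–6 and 8–16; step 7 is the side branch).

The three steps most likely to fail:

Step 13 (key step). The hydroperoxide may not add to the Pd-bound alkene in the syn sense. Pd(II) could instead decompose the hydroperoxy acetal, oxidise C2′ by β-hydride elimination in place of β-hydroxide elimination, or ionise the allylic alcohol so that the C2′-to-C6 transfer erodes. The fallback uses known stoichiometric mercury chemistry in two stages and sets out from 20. Cycloperoxymercuration (Hg(OAc)2, cat. HClO4, CH2Cl2) would close the O1–C6 bond and give the β-hydroxyalkylmercury acetate F1, the dioxane of 21 with a 1-(acetoxymercurio)-2-hydroxy-12-phenyldodecyl chain at C6. Acid-induced demercurative elimination of mercury and the C2′ hydroxyl would then give 21, where the route is rejoined before step 14; the geometry of the chain alkene does not matter because it is saturated next. If the anti-addition/anti-elimination course delivered the C6 epimer, the C2′ epimer of 20 would be used, available with the (S)-oxazaborolidine in step 9.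

Step 15. Facial selectivity in the attack on the peroxycarbenium ion may be poor: if the half-chair with the C4–O bond pseudoaxial reacts, the acetate arm enters anti to the C4 oxygen and cannot lactonise. The fallback replaces kinetic by thermodynamic control and sets out from 22. The same addition is run and the anti adduct F2, the C3 epimer of 24, is treated with Et2NH in CF3CH2OH. E1cB opening gives the hydroperoxy (E)-enoate F3, the ring-opened C6 hydroperoxide of 24 with a C2=C3 double bond. Its reversible 6-exo oxa-Michael re-addition should favour the isomer with the equatorial side chain cis to the C4 oxygen, which is 24, and step 16 drains it.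

Step 11. Acid may ionise the allylic silyl ether to the secondary/tertiary allyl cation, with methanolysis or loss of the C2′ configuration, or the exchange may run on to the gem-dihydroperoxide. The fallback replaces protic exchange by aprotic halide activation and sets out from 18. Bromodimethylborane with Et3N in CH2Cl2 at −78 °C would cleave the dimethyl acetal to the α-bromo ether F4, the 1-bromo-1-methoxy analogue of 18 with the tertiary hydroxyl as its dimethylborinate. Anhydrous H2O2 with iPr2NEt would then displace bromide and give 19 after hydrolytic work-up.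

**Further compounds**
F1 | step 13 | acetoxymercury adduct: (3RS,4S)-3-methoxy-4,6-dimethyl-1,2-dioxan-4-ol bearing at C6 a 1-(acetoxymercurio)-2-hydroxy-12-phenyldodecyl chain | C[C@]1(C([Hg]OC(C)=O)[C@@H](O)CCCCCCCCCCc2ccccc2)C[C@](C)(O)C(OC)OO1
F2 | step 15 | methyl 2-[(3R,4S,6S)-4,6-dimethyl-6-(12-phenyldodecyl)-4-[(trimethylsilyl)oxy]-1,2-dioxan-3-yl]acetate (C3 epimer of 24) | C[C@]1(CCCCCCCCCCCCc2ccccc2)C[C@](C)(O[Si](C)(C)C)[C@@H](CC(=O)OC)OO1
F3 | step 15 | methyl (2E,4S,6S)-6-hydroperoxy-4,6-dimethyl-18-phenyl-4-[(trimethylsilyl)oxy]octadec-2-enoate | C[C@@](CCCCCCCCCCCCc1ccccc1)(OO)C[C@](C)(O[Si](C)(C)C)/C=C/C(=O)OC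
F4 | step 11 | 1-bromo-1-methoxy analogue of 18 with the tertiary hydroxyl as dimethylborinate | COC(Br)[C@@](C)(OB(C)C)C/C(C)=C/[C@@H](O[Si](c1ccccc1)(c1ccccc1)C(C)(C)C)CCCCCCCCCCc1ccccc1
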